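**Structural features**

The target is a flavonol, 3-hydroxy-5,7-dimethoxy-2-(2-methoxyphenyl)-6,8-dimethyl-4H-chromen-4-one: benzo ring A is fused along C4a–C8a to the 4-pyranone ring C, and ring B, a 2-methoxyphenyl group, is bonded to C2. The molecule is achiral; the only configurational element met on the way is an alkene geometry, and it disappears when ring C becomes aromatic. Ring A carries six substituents in a fixed order: OMe on C5, Me on C6, OMe on C7, Me on C8, the ring oxygen O1 on C8a and the C4 carbonyl on C4a. The sensitive sites are the enolic C3 hydroxyl next to the C4 carbonyl (easily oxidised, strongly chelating), the C5 methoxy group peri to that carbonyl (the first ether to be cleaved by Lewis acids) and the electron-rich ring A, which is oxidised to quinones when it carries free phenols. The real difficulty is twofold: the fully substituted ring A must be assembled with every group in place, and the C3 oxygen cannot safely be introduced late by Algar–Flynn–Oyamada oxidation, because chalcones substituted at the position that becomes C5 are diverted to aurones, so this oxygen has to arrive with the C2–C3–C4 unit. The key step uses the fact that the oxygen-bearing C8a and the acyl-bearing C4a are neighbours, so they can be the two ends of an aryne, and that the methoxy group on C5, next to C4a, differentiates those two ends.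

**Logic of the disconnections**

19 from 18. The O–CH2 bond of a benzyl ether on the C3 oxygen is cut. The enolic hydroxyl stays masked until the end, and benzyl is the one group that can be removed under neutral conditions in the presence of three aryl methyl ethers. The forward step must cleave it without reducing the C2–C3 double bond.

18 from 16. The O1–C2 bond is cut and ring C is taken one oxidation level down to an open hydroxy enone. This opens the pyranone and leaves ring A and ring B joined only by a three-carbon chain that already has the C4 carbonyl and the C3 oxygen. The forward step must close the ring in the 6-endo sense and dehydrogenate C2–C3 without losing the benzyl enol ether.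

16 from 10 and 14, by way of 15. The C8a–O1 and C4a–C4 bonds are cut together. This divides the molecule into a ring A fragment and a fragment holding ring B, C2, C3 with its oxygen, and C4. Atom bookkeeping: the silicon-bearing carbon of 10 becomes C4a and the triflate-bearing carbon becomes C8a. The forward step must add oxygen at C8a and carbon at C4a, not the reverse, and acyl transfer to the aryl anion must beat its protonation.

14 from 11 and 12, by way of 13. The C2=C3 double bond (flavone numbering) is cut as an aldol condensation, leading to two commercial compounds. The forward step must dehydrate fully, keep the benzyl ether, and give the isomer with the aryl group trans to the carboxyl.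

10 from 7, by way of 8 and 9, and 7 from 6. The O–S bond of the triflate is cut, and the C4a–Si bond is traced back to an O–Si bond through an O-to-C silyl shift. This reduces the aryne precursor to an ortho-bromophenol. The forward step needs bromine–lithium exchange and silyl migration to outrun proton transfer, and a crowded phenoxide must still be triflated.

6 from 5. The C4a–Br bond is cut. Only one ring position of 5 is unsubstituted, so the forward bromination has no regiochemical choice; it only must not over-oxidise.

5 from 3, by way of 4. A carboxyl carbon is put back on the carbon that is C4a. It blocks the third nucleophilic ring position during C-methylation and, by hydrogen bonding, marks out the one hydroxyl that must stay free. The carbon removed here stands where C4 is attached later; the detour is accepted because the aryne step then brings in C4 with the whole C2–C3–ring B unit. The forward step must hydrolyse a hindered ester and decarboxylate.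

3 from 2, and 2 from 1. Two O–CH3 bonds (on the C5 and C7 oxygens) are cut, then the two C–CH3 bonds at C6 and C8. This leads to a commercial phloroglucinol ester. The forward steps need C- over O-alkylation first and then site-selective O-alkylation.

**Other disconnections considered**

Alternative 1: The cut runs through C3–C4 and O1–C2, removing C2, C3 and ring B as an alkyne.
- Forward step: 2-hydroxy-4,6-dimethoxy-3,5-dimethylbenzaldehyde A1 and triisopropyl{[(2-methoxyphenyl)ethynyl]oxy}silane A2 would be combined under [Cp*RhCl2]2 (trivalent rhodium) with Cu(OAc)2 (divalent copper) as terminal oxidant. The phenol directs cleavage of the formyl C–H bond, the alkyne inserts into the acyl–rhodium bond, and C–O reductive elimination closes ring C to the silyl-protected flavonol A3. Fluoride would then free the target.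
- In favour: ring C is closed at its final oxidation level in one operation with the C3 oxygen in place. O1 and C4a are fixed by A1, so ring A poses no regiochemical question; on this point it is better than the chosen plan. A1 is one formylation away from 5, so it is also better on step count (about seven steps against ten).
- Against: the insertion must place the siloxy carbon on the acyl side. The usual preference of an aryl-bearing alkyne carbon for the position next to the metal would do that, but an ynol ether is polarised with the ring B carbon as its nucleophilic end, and the outcome cannot be predicted with confidence. Siloxyalkynes are also protonated by phenols and by the acetic acid released from Cu(OAc)2 and then acylate the phenol of A1, which is the directing group the catalysis needs. A2 requires its own multistep preparation.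
- Comparison: both plans attach ring C to a preformed ring A. The aryne insertion belongs to a documented reaction class with a bias of known direction; this annulation would rest on an alkyne class for which the catalysis is not established. Alternative 1 is superior in step count and inferior in predictability.

Alternative 2: Ring A itself is disconnected: C8–C8a and C6–C7 are cut, and C4a–C8a is opened and re-formed.
- Forward step: 3-methoxy-2-methylcyclobut-2-enone A4 and 1-methoxypropyne A5 are heated. A 4π opening, a [2+2] addition of the alkyne, a second 4π opening, a 6π closure and tautomerisation (Danheiser benzannulation) would give 3,5-dimethoxy-2,4-dimethylphenol A6, which is the same compound as 5.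
- In favour: the order of the six substituents follows from the connectivity of the two components, so nothing depends on selective C- versus O-methylation. On regiochemical certainty of ring A it is better than steps 1 to 3.
- Against: it supplies 5 but leaves the attachment of C4 and the closure of ring C untouched, so everything from step 4 onward would be unchanged. A4 and A5 are not shelf compounds, A5 is a volatile ynol ether, and A4, a vinylogous ester, is expected to open less readily than alkyl-substituted cyclobutenones.
- Comparison: equal in structure from 5 onward. Mechanistically it is a pericyclic cascade with built-in regiocontrol against three polar steps whose selectivity must be steered. No gain in step economy is expected once the preparations of A4 and A5 are counted.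

Alternative 3: The cut is the C3–C4 bond at the chromane oxidation level.
- Forward step: 2-[1-(2-methoxyphenyl)-2-oxoethoxy]-4,6-dimethoxy-3,5-dimethylbenzaldehyde A7 is treated with SmI2 (divalent samarium). One-electron reduction of both formyl groups and coupling of the two carbonyl carbons closes ring C as 5,7-dimethoxy-2-(2-methoxyphenyl)-6,8-dimethylchromane-3,4-diol A8, a mixture of racemic diastereomers.
- In favour: an intramolecular pinacol closure to a six-membered ring at low temperature is milder than a 125 °C aryne reaction, and on this point it is better. Ring A poses no regiochemical question and O3 needs no protecting group; on these points it is equal or better.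
- Against: A7 has an aryloxy group alpha to the aliphatic formyl group, and such carbonyl compounds are prone to reductive C–O cleavage by SmI2, which would expel the ring A phenoxide in competition with coupling. A7 is an easily enolised aldehyde that must be made by O-alkylation of a hindered, chelated phenol with a secondary benzylic electrophile. A8 lies four electrons below the target and has three stereocentres made only to be destroyed; C4 must be oxidised selectively beside the C3 alcohol and C2–C3 then dehydrogenated.
- Comparison: the chosen plan delivers C4 as a ketone and needs one two-electron oxidation after the key step, against two here. Alternative 3 is a radical-anion coupling with a built-in fragmentation risk, against a polar insertion. It is clearly worse in step economy.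

Key step: step 8

Assumption: a minor content of the E isomer in 14, or partial closure of 16 to 17 during step 8, is of no consequence, because step 9 erases the alkene geometry and converts both 16 and 17 into 18.

**Route**

Step 1
Reactants: 1 methyl 2,4,6-trihydroxybenzoate
Product: 2 methyl 2,4,6-trihydroxy-3,5-dimethylbenzoate
Conditions: MeI (2.1 equiv), NaOMe (3 equiv), MeOH, 0 °C to reflux
Reagents that add atoms: iodomethane, CI
Why: C-Alkylation of an acylphloroglucinol: the ambident phenoxide reacts with soft MeI at carbon in methanol, and the ester occupies the third ring position so only the two free carbons can be methylated. Limiting MeI to two equivalents restrains a second methylation at the same carbon.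

Step 2
Reactants: 2 methyl 2,4,6-trihydroxy-3,5-dimethylbenzoate
Product: 3 methyl 2-hydroxy-4,6-dimethoxy-3,5-dimethylbenzoate
Conditions: Me2SO4 (2.1 equiv), K2CO3, acetone, reflux
Reagents that add atoms: dimethyl sulfate, COS(=O)(=O)OC
Why: Williamson O-methylation with a hard electrophile under weak base: the para hydroxyl and one ortho hydroxyl react, while the last ortho hydroxyl is held in a hydrogen bond to the ester carbonyl and is much less nucleophilic. Two equivalents should therefore leave free exactly the oxygen that becomes O1.

Step 3
Reactants: 3 methyl 2-hydroxy-4,6-dimethoxy-3,5-dimethylbenzoate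
Product: 5 3,5-dimethoxy-2,4-dimethylphenol, via 2-hydroxy-4,6-dimethoxy-3,5-dimethylbenzoic acid 4 (not isolated)
Conditions: KOH, MeOH–H2O, reflux; then HCl (pH 1), 70 °C
Reagents that add atoms: none
Why: Saponification gives 4, which loses CO2 on acidification and warming by ipso-protonation of the very electron-rich ring (protodecarboxylation of a 2,4,6-trioxygenated benzoic acid). The carboxyl group has then done its work as blocking and differentiating group.

Step 4
Reactants: 5 3,5-dimethoxy-2,4-dimethylphenol
Product: 6 2-bromo-3,5-dimethoxy-4,6-dimethylphenol
Conditions: NBS (1.0 equiv), MeCN, −20 to 0 °C, dark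
Reagents that add atoms: N-bromosuccinimide, O=C1CCC(=O)N1Br
Why: Electrophilic aromatic bromination at the only unsubstituted ring carbon, activated by ortho OH, ortho OMe and para OMe. One equivalent at low temperature avoids ipso attack and oxidation to a quinone.

Step 5
Reactants: 6 2-bromo-3,5-dimethoxy-4,6-dimethylphenol
Product: 7 (2-bromo-3,5-dimethoxy-4,6-dimethylphenoxy)trimethylsilane
Conditions: HMDS, THF, 70 °C; evaporate, use crude
Reagents that add atoms: hexamethyldisilazane, C[Si](C)(C)N[Si](C)(C)C
Why: O-Silylation of the phenol with HMDS, whose only by-product is ammonia, so the moisture-sensitive silyl ether can be carried on without purification.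

Step 6
Reactants: 7 (2-bromo-3,5-dimethoxy-4,6-dimethylphenoxy)trimethylsilane
Product: 10 3,5-dimethoxy-2,4-dimethyl-6-(trimethylsilyl)phenyl trifluoromethanesulfonate, via aryllithium 8 (not isolated), via lithium silylphenoxide 9 (not isolated)
Conditions: n-BuLi, THF, −100 to −78 °C; then Tf2O, −100 to −78 °C
Reagents that add atoms: trifluoromethanesulfonic anhydride, O=S(=O)(OS(=O)(=O)C(F)(F)F)C(F)(F)F
Why: Bromine–lithium exchange gives 8, which undergoes the anionic 1,3 O-to-C silyl shift (retro-Brook rearrangement) to 9. Triflation of 9 gives the ortho-silylaryl triflate, the standard fluoride-triggered aryne precursor.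

Step 7
Reactants: 11 methyl benzyloxyacetate; 12 2-methoxybenzaldehyde
Product: 14 (Z)-2-(benzyloxy)-3-(2-methoxyphenyl)acrylic acid, via methyl ester 13 (not isolated)
Conditions: NaOMe, MeOH, 0 °C to reflux (11 in excess); then 2 M NaOH, 60 °C; HCl; recrystallise
Reagents that add atoms: sodium hydroxide (aqueous), [Na+].[OH-]
Why: Methoxide-mediated aldol condensation of the ester enolate of 11 with the non-enolisable aldehyde 12, followed by E1cB dehydration to 13 and saponification in the same flask. The isomer with aryl trans to the carboxyl (Z by the sequence rule) is the thermodynamic one and should be purified by crystallisation of the acid.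

Step 8
Reactants: 10 3,5-dimethoxy-2,4-dimethyl-6-(trimethylsilyl)phenyl trifluoromethanesulfonate; 14 (Z)-2-(benzyloxy)-3-(2-methoxyphenyl)acrylic acid
Product: 16 (Z)-2-(benzyloxy)-1-(2-hydroxy-4,6-dimethoxy-3,5-dimethylphenyl)-3-(2-methoxyphenyl)prop-2-en-1-one, via aryne 15 (not isolated)
Conditions: CsF (4 equiv), THF, 125 °C, sealed tube; 14 (1.5 equiv), 10 limiting
Reagents that add atoms: none
Why: Fluoride attacks silicon of 10 and triflate leaves from the neighbouring carbon, giving aryne 15 with its strained bond between C4a and C8a, while 14 is present as its cesium carboxylate. The carboxylate oxygen adds to C8a, the resulting C4a aryl anion attacks the adjacent ester carbonyl (4-exo-trig) to give a four-membered alkoxide, and opening of that ring breaks the acyl–oxygen bond, so that C4 ends on C4a and the oxygen stays on C8a as a phenoxide that is protonated on work-up. The closest known reaction type is the fluoride-mediated insertion of arynes into the acyl C–O bond of carboxylic acids to give ortho-hydroxyaryl ketones, known for aromatic and for α,β-unsaturated acids in hot THF. No ring remains in the product, since the four-membered ring is transient, and no stereocentre is formed; the Z alkene of 14 is not involved. The selectivity required is the direction of addition across the aryne: the σ-withdrawing methoxy group on C5 makes the remote terminus C8a the electrophilic one and stabilises the negative charge developing on C4a, and this bias should outweigh the modest steric opposition of the C8 methyl group. Acyl transfer must also beat protonation of the aryl anion, which would stop at the aryl ester; an aprotic medium, sparingly soluble CsF (slow aryne release, HF bound as CsHF2) and high temperature serve this, and the fully substituted ring offers no other reactive site. Acid 14, made in one step, is used in excess so that the six-step triflate 10 is the limiting component. Any 16 that closes to 17 under the basic conditions is carried forward, since step 9 converts both.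

Step 9
Reactants: 16 (Z)-2-(benzyloxy)-1-(2-hydroxy-4,6-dimethoxy-3,5-dimethylphenyl)-3-(2-methoxyphenyl)prop-2-en-1-one
Product: 18 3-(benzyloxy)-5,7-dimethoxy-2-(2-methoxyphenyl)-6,8-dimethyl-4H-chromen-4-one, via 3-benzyloxyflavanone 17 (not isolated)
Conditions: I2 (10 mol %), DMSO, 120 °C
Reagents that add atoms: none
Why: Iodine-catalysed oxidative cyclisation of a 2'-hydroxychalcone in DMSO: 6-endo oxa-Michael addition of the C8a hydroxyl to C2 gives 17, iodination at C3 and loss of HI (ionisation assisted by the benzyloxy oxygen) give the chromone, and DMSO reoxidises HI to I2. The alkene geometry of 16 is irrelevant because C2 and C3 both end up sp2 in the pyranone ring.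

Step 10
Reactants: 18 3-(benzyloxy)-5,7-dimethoxy-2-(2-methoxyphenyl)-6,8-dimethyl-4H-chromen-4-one
Product: 19 3-hydroxy-5,7-dimethoxy-2-(2-methoxyphenyl)-6,8-dimethyl-4H-chromen-4-one
Conditions: H2 (1 atm), 10% Pd/C, EtOAc–MeOH, rt
Reagents that add atoms: none
Why: Hydrogenolysis of the benzyl ether under neutral conditions frees the C3 hydroxyl without touching the aryl methyl ethers, whereas a Lewis acid would attack the C5 methoxy group. The C2–C3 double bond is part of a vinylogous ester and should not be reduced at 1 atm.

**Compound list**

1 | methyl 2,4,6-trihydroxybenzoate | COC(=O)c1c(O)cc(O)cc1O | starting material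
2 | methyl 2,4,6-trihydroxy-3,5-dimethylbenzoate | COC(=O)c1c(O)c(C)c(O)c(C)c1O | intermediate
3 | methyl 2-hydroxy-4,6-dimethoxy-3,5-dimethylbenzoate | COC(=O)c1c(O)c(C)c(OC)c(C)c1OC | intermediate
4 | 2-hydroxy-4,6-dimethoxy-3,5-dimethylbenzoic acid | OC(=O)c1c(O)c(C)c(OC)c(C)c1OC | intermediate (not isolated)
5 | 3,5-dimethoxy-2,4-dimethylphenol | Oc1cc(OC)c(C)c(OC)c1C | intermediate
6 | 2-bromo-3,5-dimethoxy-4,6-dimethylphenol | Oc1c(Br)c(OC)c(C)c(OC)c1C | intermediate
7 | (2-bromo-3,5-dimethoxy-4,6-dimethylphenoxy)trimethylsilane | C[Si](C)(C)Oc1c(Br)c(OC)c(C)c(OC)c1C | intermediate
8 | {2,4-dimethoxy-3,5-dimethyl-6-[(trimethylsilyl)oxy]phenyl}lithium | [Li]c1c(OC)c(C)c(OC)c(C)c1O[Si](C)(C)C | intermediate (not isolated)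
9 | lithium 3,5-dimethoxy-2,4-dimethyl-6-(trimethylsilyl)phenoxide | [Li+].[O-]c1c(C)c(OC)c(C)c(OC)c1[Si](C)(C)C | intermediate (not isolated)
10 | 3,5-dimethoxy-2,4-dimethyl-6-(trimethylsilyl)phenyl trifluoromethanesulfonate | COc1c(C)c(OC)c(C)c(OS(=O)(=O)C(F)(F)F)c1[Si](C)(C)C | intermediate
11 | methyl benzyloxyacetate | COC(=O)COCc1ccccc1 | starting material
12 | 2-methoxybenzaldehyde | COc1ccccc1C=O | starting material
13 | methyl (Z)-2-(benzyloxy)-3-(2-methoxyphenyl)acrylate | COc1ccccc1/C=C(\OCc1ccccc1)C(=O)OC | intermediate (not isolated)
14 | (Z)-2-(benzyloxy)-3-(2-methoxyphenyl)acrylic acid | COc1ccccc1/C=C(\OCc1ccccc1)C(=O)O | intermediate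
15 | 3,5-dimethoxy-4,6-dimethylbenzyne (1,2-didehydro-3,5-dimethoxy-4,6-dimethylbenzene) | COC1=C(C)C(OC)=C(C)C#C1 | intermediate (not isolated)
16 | (Z)-2-(benzyloxy)-1-(2-hydroxy-4,6-dimethoxy-3,5-dimethylphenyl)-3-(2-methoxyphenyl)prop-2-en-1-one | COc1ccccc1/C=C(\OCc1ccccc1)C(=O)c1c(O)c(C)c(OC)c(C)c1OC | intermediate
17 | 3-(benzyloxy)-5,7-dimethoxy-2-(2-methoxyphenyl)-6,8-dimethylchroman-4-one (racemic, mixture of diastereomers, both centres erased) | COc1ccccc1C1Oc2c(C)c(OC)c(C)c(OC)c2C(=O)C1OCc1ccccc1 | intermediate (not isolated)
18 | 3-(benzyloxy)-5,7-dimethoxy-2-(2-methoxyphenyl)-6,8-dimethyl-4H-chromen-4-one | COc1ccccc1-c1oc2c(C)c(OC)c(C)c(OC)c2c(=O)c1OCc1ccccc1 | intermediate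
19 | 3-hydroxy-5,7-dimethoxy-2-(2-methoxyphenyl)-6,8-dimethyl-4H-chromen-4-one | COc1ccccc1-c1oc2c(C)c(OC)c(C)c(OC)c2c(=O)c1O | target

**Step count and least certain steps**

Total: 10 steps. Longest linear sequence: 9 steps (steps 1 to 6, then 8, 9 and 10); step 7 is a one-step branch.

Step 8 (key step). Two processes are most likely to go wrong. The C4a aryl anion may be protonated before it reaches the ester carbonyl, so that the sequence stops at O-arylation. The carboxylate may also add with the reverse orientation, because the C8 methyl group crowds the carbon that must take oxygen; and the hindered anion has to attack a conjugated, less electrophilic carbonyl. The fallback generates the same aryl anion by known chemistry and sets out from 6 and 14. Steglich esterification (DCC, DMAP, CH2Cl2) gives 2-bromo-3,5-dimethoxy-4,6-dimethylphenyl (Z)-2-(benzyloxy)-3-(2-methoxyphenyl)acrylate F1. Bromine–lithium exchange with n-BuLi in THF at −100 °C then triggers the anionic Fries-type 1,3 O-to-C acyl shift and rejoins the route at 16. The oxygen is on C8a from the start and the metal is generated only on C4a, so orientation is not in question and no proton source is present. Steps 5 and 6 would not be needed; the fallback's own risk is attack of the alkyllithium on the unsaturated ester.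

Step 1. Over-alkylation is the likely failure: a second methyl group enters at an already methylated carbon with loss of aromaticity, and some O-methylation occurs because the phenoxide is ambident. The fallback sets out from 1. Double Mannich aminomethylation (aqueous formaldehyde, morpholine, EtOH) gives methyl 2,4,6-trihydroxy-3,5-bis(morpholin-4-ylmethyl)benzoate F2, which cannot be alkylated twice at one carbon. Hydrogenolysis of the two benzylic C–N bonds (H2, Pd/C, AcOH, 60 °C) returns to the route at 2.

Step 2. Loss of site selectivity is the likely failure: methylation runs on to the chelated hydroxyl or stops early. The fallback sets out from 2. Exhaustive methylation (MeI, K2CO3, DMF) gives methyl 2,4,6-trimethoxy-3,5-dimethylbenzoate F3. BCl3 (1 equiv, CH2Cl2, −78 to 0 °C) then removes one methyl group from an ortho methoxy group through chelation to the ester carbonyl; the two ortho groups are equivalent, so either cleavage rejoins the route at 3.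

Step 6. The aryllithium may be quenched by proton transfer before the silyl shift, or triflation of a phenoxide flanked by SiMe3 and methyl may be so slow that Tf2O is consumed by THF. The fallback sets out from 5. Isopropyl isocyanate with catalytic Et3N gives 3,5-dimethoxy-2,4-dimethylphenyl isopropylcarbamate F4. In situ N-silylation (TMSOTf, TMEDA), carbamate-directed ortho-lithiation at the only ring hydrogen (n-BuLi, −78 °C) and a TMSCl quench give 3,5-dimethoxy-2,4-dimethyl-6-(trimethylsilyl)phenyl isopropylcarbamate F5. Cleavage of the carbamate with Et2NH and DBU and triflation of the liberated phenoxide with PhNTf2 in the same flask return to the route at 10, by-passing 6 and 7.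

Step 9. Acid-promoted loss or hydrolysis of the benzyl enol ether at 120 °C is possible, since HI is present in low concentration, and the sequence may stop at the flavanone stage. The fallback sets out from 16. NaOAc in refluxing EtOH effects the oxa-Michael closure to 17, which is isolated this time. Hydrogenolysis (H2, Pd/C) gives 3-hydroxy-5,7-dimethoxy-2-(2-methoxyphenyl)-6,8-dimethylchroman-4-one F6. Dehydrogenation with I2 and KOAc in hot AcOH, the classical conversion of dihydroflavonols into flavonols, arrives directly at 19, by-passing 18.

**Further compounds**

F1 | step 8 | 2-bromo-3,5-dimethoxy-4,6-dimethylphenyl (Z)-2-(benzyloxy)-3-(2-methoxyphenyl)acrylate | COc1ccccc1/C=C(\OCc1ccccc1)C(=O)Oc1c(Br)c(OC)c(C)c(OC)c1C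
F2 | step 1 | methyl 2,4,6-trihydroxy-3,5-bis(morpholin-4-ylmethyl)benzoate | COC(=O)c1c(O)c(CN2CCOCC2)c(O)c(CN2CCOCC2)c1O
F3 | step 2 | methyl 2,4,6-trimethoxy-3,5-dimethylbenzoate | COC(=O)c1c(OC)c(C)c(OC)c(C)c1OC
F4 | step 6 | 3,5-dimethoxy-2,4-dimethylphenyl isopropylcarbamate | CC(C)NC(=O)Oc1cc(OC)c(C)c(OC)c1C
F5 | step 6 | 3,5-dimethoxy-2,4-dimethyl-6-(trimethylsilyl)phenyl isopropylcarbamate | CC(C)NC(=O)Oc1c(C)c(OC)c(C)c(OC)c1[Si](C)(C)C
F6 | step 9 | 3-hydroxy-5,7-dimethoxy-2-(2-methoxyphenyl)-6,8-dimethylchroman-4-one (racemic, trans expected, both centres erased) | COc1ccccc1C1Oc2c(C)c(OC)c(C)c(OC)c2C(=O)C1O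
A1 | alternative 1 | 2-hydroxy-4,6-dimethoxy-3,5-dimethylbenzaldehyde | O=Cc1c(O)c(C)c(OC)c(C)c1OC
A2 | alternative 1 | triisopropyl{[(2-methoxyphenyl)ethynyl]oxy}silane | COc1ccccc1C#CO[Si](C(C)C)(C(C)C)C(C)C
A3 | alternative 1 | 5,7-dimethoxy-2-(2-methoxyphenyl)-6,8-dimethyl-3-[(triisopropylsilyl)oxy]-4H-chromen-4-one | COc1ccccc1-c1oc2c(C)c(OC)c(C)c(OC)c2c(=O)c1O[Si](C(C)C)(C(C)C)C(C)C
A4 | alternative 2 | 3-methoxy-2-methylcyclobut-2-enone | COC1=C(C)C(=O)C1
A5 | alternative 2 | 1-methoxypropyne | CC#COC
A6 | alternative 2 | 3,5-dimethoxy-2,4-dimethylphenol (identical with 5) | Oc1cc(OC)c(C)c(OC)c1C
A7 | alternative 3 | 2-[1-(2-methoxyphenyl)-2-oxoethoxy]-4,6-dimethoxy-3,5-dimethylbenzaldehyde (racemic) | COc1ccccc1C(C=O)Oc1c(C)c(OC)c(C)c(OC)c1C=O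
A8 | alternative 3 | 5,7-dimethoxy-2-(2-methoxyphenyl)-6,8-dimethylchromane-3,4-diol (racemic, mixture of diastereomers) | COc1ccccc1C1Oc2c(C)c(OC)c(C)c(OC)c2C(O)C1O
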